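**Retrosynthetic overview**

1. Numbering (germacranolide): ring A is the ten-membered carbocycle C1 (ketone) to C10 (C–OAc); ring B is the butenolide O–C6–C7=C11–C12(=O); C13 is the CH2OAc on C11. The C10 acetate and C1 ketone come last from a C1/C10 cyclic orthoacetate; O8 methacrylate and O13 acetate are late acylations.
2. Ring B ⇐ oxidative lactonisation of a cis C6–OH/C12–OH pair; 4,5-epoxide plus C6–OH ⇐ Payne rearrangement of a cis-5,6-epoxide ⇐ C4–OH-directed epoxidation of a (5Z)-olefin.
3. Ring A ⇐ key step: tandem silicon-tethered enyne/diene ring-closing metathesis of an acyclic dienyne, forming C7=C11 inside a temporary seven-membered O8–Si–O13 ring and then C5=C6.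
4. Enabling feature: C5 and C6 are vicinal CH–O carbons of ring A next to the C4 carbinol (a masked Z-olefin), and the C7=C11 olefin of ring B carries O8 and O13 in a cis-1,4 relationship, so a temporary silicon bridge can fix its geometry.
5. Dienyne ⇐ C1–C2 union of iodide 3 ((R)-linalool supplies C4) with lactol 13 (pyruvate aldol sets C10, transfer hydrogenation sets C8). Ring order: temporary lactone/lactol → ring A with silaketal (step 12) → epoxide (steps 13, 14) → ring B (step 17).

Key step: step 12

Remark: C1 (from step 8 on) and the orthoester carbon (from step 10 on) are carried as epimer mixtures because both centres are destroyed in step 19; their SMILES carry no descriptor, and from compound 14 on descriptive names use target locants.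

**Route**

Step 1
Reactants: 1 (R)-linalool
Product: 2 (5R)-5-ethenyl-5-methyloxolan-2-ol (anomer mixture)
Conditions: O3 (1 equiv, Sudan Red 7B end point), CH2Cl2/MeOH, −78 °C; then Me2S
Reagents that add atoms: ozone, O=[O+][O-]
Why: Ozonolysis is selective for the electron-rich trisubstituted olefin over the vinyl group, and the γ-hydroxy aldehyde closes to the lactol without touching the carbinol stereocentre (future C4).

Step 2
Reactants: 2 lactol
Product: 3 (3R)-5-iodo-3-methylpent-1-en-3-yl formate
Conditions: PhI(OAc)2, I2, cyclohexane/CH2Cl2, visible light (tungsten lamp), rt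
Reagents that add atoms: iodine, II
Why: Suárez-type hypoiodite alkoxy-radical fragmentation: β-scission of the anomeric alkoxy radical gives the formate and a primary radical trapped by iodine, while the hindered vinyl group on the oxygenated quaternary carbon should resist acetyl hypoiodite.

Step 3
Reactants: 4 2-methylidenepropane-1,3-diol (3 equiv)
Product: 5 2-{[(4-methoxyphenyl)methoxy]methyl}prop-2-en-1-ol
Conditions: NaH (1 equiv), PMBCl, n-Bu4NI (cat.), THF/DMF, 0 °C → rt
Reagents that add atoms: 4-methoxybenzyl chloride, COc1ccc(CCl)cc1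
Why: Williamson mono-etherification of the symmetric diol used in excess gives the C11/C12/C13 unit with O12 protected.

Step 4
Reactants: 6 4-(trimethylsilyl)but-3-yn-2-one
Product: 7 trimethyl{[4-(trimethylsilyl)but-1-en-3-yn-2-yl]oxy}silane
Conditions: TMSOTf, Et3N, Et2O, 0 °C
Reagents that add atoms: trimethylsilyl trifluoromethanesulfonate, C[Si](C)(C)OS(=O)(=O)C(F)(F)F
Why: Soft enolisation of the methyl ketone gives the silyl enol ether needed as the Mukaiyama aldol donor.

Step 5
Reactants: 7 enolsilane; 8 methyl pyruvate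
Product: 10 methyl (2R)-2-hydroxy-2-methyl-4-oxo-6-(trimethylsilyl)hex-5-ynoate, via silyl ether 9 (not isolated)
Conditions: Cu(OTf)2 (10 mol %), 2,2'-(propane-2,2-diyl)bis[(4R)-4-tert-butyl-4,5-dihydrooxazole] (11 mol %), THF, −78 °C; then 1 M HCl
Reagents that add atoms: none
Why: Copper–bis(oxazoline)-catalysed Mukaiyama aldol addition to the chelated pyruvate sets the tertiary carbinol C10 as R through facial shielding by the (R,R)-ligand (the enantiomeric ligand is the one associated with S products in this reaction class), and acid work-up cleaves the silyl ether.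

Step 6
Reactants: 10 aldol adduct
Product: 12 (3R,5S)-3-hydroxy-3-methyl-5-[(trimethylsilyl)ethynyl]oxolan-2-one, via diol ester 11 (not isolated)
Conditions: RuCl(p-cymene)[(S,S)-TsDPEN] (1 mol %), HCO2H/Et3N 5:2, CH2Cl2, rt; then PPTS (cat.), toluene, 50 °C
Reagents that add atoms: none
Why: Noyori-type asymmetric transfer hydrogenation of the alkynyl ketone sets C8 as S by catalyst control (alkynyl versus alkyl differentiation), and the γ-hydroxy ester then lactonises.

Step 7
Reactants: 12 hydroxy lactone
Product: 13 (3R,5S)-3-methyl-5-[(trimethylsilyl)ethynyl]oxolane-2,3-diol (C2 epimers)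
Conditions: i-Bu2AlH (2.2 equiv), CH2Cl2, −78 °C; aq. Rochelle salt
Reagents that add atoms: none
Why: Partial lactone reduction stops at the lactol (stable aluminium hemiacetal at low temperature) and unmasks C1 at the aldehyde level.

Step 8
Reactants: 13 lactol; 3 iodo formate
Product: 14 (3R,7R,9S)-6,7,9-trihydroxy-3,7-dimethyl-11-(trimethylsilyl)undec-1-en-10-yn-3-yl formate (C6 epimers; C6 = target C1)
Conditions: CrCl2 (4 equiv), cobalt phthalocyanine Co(C32H16N8) (5 mol %), DMF, rt
Reagents that add atoms: none
Why: Cobalt-mediated alkylchromium (Nozaki–Hiyama-type) addition of the primary iodide to the open hydroxy-aldehyde form of the lactol forms C1–C2 chemoselectively beside the formate and free hydroxyls; the uncontrolled C1 centre later becomes the ketone.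

Step 9
Reactants: 14 triol; 5 allylic alcohol
Product: 16 14 silylated at O8 as the diisopropylsilyl ketal with 5 (C1–OH and C10–OH free), via chlorosilane 15 (not isolated)
Conditions: 5, i-Pr2SiCl2 (3 equiv), Et3N, CH2Cl2, 0 °C, excess silane evaporated; then 14, imidazole, DMF, −20 °C
Reagents that add atoms: dichlorodi(propan-2-yl)silane, CC(C)[Si](Cl)(Cl)C(C)C
Why: Unsymmetrical silaketal formation: the bulky alkoxy(chloro)silane should silylate the unhindered propargylic C8 hydroxyl in preference to the neopentyl-type C1 hydroxyl and the tertiary C10 hydroxyl.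

Step 10
Reactants: 16 silaketal diol
Product: 17 cyclic orthoacetate of 16 (C1/C10 diol closed as a 2-methoxy-2-methyl-1,3-dioxolane)
Conditions: MeC(OMe)3, PPTS (5 mol %), 4 Å molecular sieves, CH2Cl2, rt
Reagents that add atoms: trimethyl orthoacetate, CC(OC)(OC)OC
Why: Acid-catalysed orthoester exchange masks the C1/C10 1,2-diol as a base-stable five-membered orthoacetate that will later deliver the tertiary C10 acetate.

Step 11
Reactants: 17 orthoacetate
Product: 18 dienyne: 17 with free C4 tertiary alcohol and terminal alkyne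
Conditions: K2CO3 (0.5 equiv), MeOH, 0 °C
Reagents that add atoms: none
Why: Mild base methanolysis removes the tertiary formate and protodesilylates the alkynylsilane in one operation, while the silaketal and orthoester are base-stable.

Step 12
Reactants: 18 dienyne
Product: 20 ring A diene (4R,5Z,8S,10R) with C4–OH, O8–Si(i-Pr)2–O13 ring, O12–PMB and C1/C10 orthoacetate, via triene 19 (not isolated)
Conditions: second-generation Grubbs catalyst (H2IMes)(PCy3)Cl2Ru=CHPh (15 mol %), toluene (1 mM), ethylene (1 atm), 40 °C; then argon sparge, 80 °C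
Reagents that add atoms: none
Why: Under ethylene the ruthenium methylidene adds to the terminal alkyne with C–C bond formation at C6, and the resulting C7 carbene closes onto the tethered C11=CH2 olefin to give triene 19; once ethylene is purged, metathesis between the C6 vinyl group and the C5 vinyl group forms C5=C6 and releases ethylene. The closest known reaction types are silicon-tethered ring-closing enyne metathesis and ring-closing diene metathesis to ten-membered carbocycles, run here as a tandem dienyne sequence. The seven-membered silaketal ring closes in the exo enyne mode and ring A closes by diene metathesis at C5–C6. No stereocentre is formed, but two olefin geometries are set: the tether forces C13 cis to C8 (hence C12 cis to C6, as the lactone needs), and C5=C6 should be Z because the E cyclodecene bearing the exocyclic diene is much more strained and the metathesis is reversible at 80 °C. The step needs chemoselectivity (alkyne first, then the two vinyl groups) and cyclisation over oligomerisation, which the ethylene-then-argon protocol, the tethered olefin, the quaternary C4 and C10 centres and 1 mM dilution should secure.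

Step 13
Reactants: 20 ring A diene
Product: 21 cis-5,6-epoxide (4R,5S,6S,8S,10R) with free C4–OH
Conditions: VO(acac)2 (5 mol %), t-BuOOH (1.5 equiv), CH2Cl2, 0 °C
Reagents that add atoms: tert-butyl hydroperoxide, CC(C)(C)OO
Why: Hydroxyl-directed vanadium-catalysed epoxidation: with the C4–OH bound to vanadium (O–C4–C5=C6 dihedral near 45°, OH inside and methyl outside to minimise A(1,3) strain with C7) oxygen is delivered syn to the hydroxyl, which for 4R should give 5S,6S and leave the tetrasubstituted olefin untouched.

Step 14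
Reactants: 21 cis-epoxy alcohol
Product: 23 4,5-epoxide (4R,5R,6S,8S,10R) with free C6–OH, C8–OH and C13–OH, via triol epoxide 22 (not isolated)
Conditions: n-Bu4NF (2.5 equiv), THF, 0 °C; then 0.5 M aq. NaOH, t-BuOH, rt; pH 7 buffer
Reagents that add atoms: none
Why: Fluoride cleaves the silaketal and hydroxide then effects the Payne rearrangement, in which the C4 alkoxide opens the cis-epoxide at C5 with inversion (5S to 5R) while C6 keeps its oxygen and configuration; the equilibrium should favour the trisubstituted epoxide and the secondary allylic alkoxide.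

Step 15
Reactants: 23 triol
Product: 24 C13 acetate of 23
Conditions: Ac2O (1.1 equiv), 2,4,6-collidine, CH2Cl2, −20 °C
Reagents that add atoms: acetic anhydride, CC(=O)OC(C)=O
Why: Selective acetylation of the primary C13 hydroxyl over the two secondary hydroxyls with a hindered base at low temperature.

Step 16
Reactants: 24 acetate
Product: 25 C12 alcohol (PMB removed)
Conditions: DDQ (1.3 equiv), CH2Cl2/pH 7 phosphate buffer 10:1, 0 °C
Reagents that add atoms: none
Why: Buffered oxidative PMB ether cleavage frees the C12 hydroxyl without harming the orthoester or the epoxide.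

Step 17
Reactants: 25 triol acetate
Product: 26 butenolide (ring B closed) with free C8–OH, C13–OAc and C1/C10 orthoacetate
Conditions: TEMPO (0.2 equiv), PhI(OAc)2 (2.5 equiv), NaHCO3, CH2Cl2, rt
Reagents that add atoms: none
Why: Oxidative lactonisation: only the primary allylic C12 alcohol is oxidised, the aldehyde is trapped by the cis C6 hydroxyl as the lactol and oxidised on to the lactone, so the butenolide C6–H never meets base.

Step 18
Reactants: 26 hydroxy butenolide
Product: 27 C8 methacrylate of 26
Conditions: methacrylic anhydride (1.5 equiv), DMAP (0.1 equiv), pyridine, CH2Cl2, 0 °C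
Reagents that add atoms: methacrylic anhydride, CC(=C)C(=O)OC(=O)C(C)=C
Why: DMAP-catalysed acylation of the only free hydroxyl (C8) under weakly basic conditions.

Step 19
Reactants: 27 orthoacetate
Product: 29 glaucolide A, via hydroxy acetate 28 (not isolated)
Conditions: AcOH/THF/H2O 1:4:1, 0 °C; solvent exchange; then Dess–Martin periodinane (1.5 equiv), NaHCO3, CH2Cl2, 0 °C → rt
Reagents that add atoms: water, O
Why: Mild acid hydrolysis of the cyclic orthoacetate should expel the less hindered secondary oxygen and leave the acetate on the tertiary C10 oxygen (as in the classical preparation of corticoid 17-monoesters from 17,21-orthoesters), and immediate Dess–Martin oxidation of the freed C1 alcohol gives the ketone before acyl migration can occur.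

**Compound list**

1 | (R)-linalool, (3R)-3,7-dimethylocta-1,6-dien-3-ol | C=C[C@](C)(O)CCC=C(C)C | starting material
2 | (5R)-5-ethenyl-5-methyloxolan-2-ol (anomer mixture) | C=C[C@@]1(C)CCC(O)O1 | intermediate
3 | (3R)-5-iodo-3-methylpent-1-en-3-yl formate | C=C[C@](C)(OC=O)CCI | intermediate
4 | 2-methylidenepropane-1,3-diol | C=C(CO)CO | starting material
5 | 2-{[(4-methoxyphenyl)methoxy]methyl}prop-2-en-1-ol | C=C(CO)COCc1ccc(OC)cc1 | intermediate
6 | 4-(trimethylsilyl)but-3-yn-2-one | CC(=O)C#C[Si](C)(C)C | starting material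
7 | trimethyl{[4-(trimethylsilyl)but-1-en-3-yn-2-yl]oxy}silane | C=C(O[Si](C)(C)C)C#C[Si](C)(C)C | intermediate
8 | methyl pyruvate | CC(=O)C(=O)OC | starting material
9 | methyl (2R)-2-methyl-4-oxo-6-(trimethylsilyl)-2-[(trimethylsilyl)oxy]hex-5-ynoate (not isolated) | COC(=O)[C@](C)(O[Si](C)(C)C)CC(=O)C#C[Si](C)(C)C | intermediate
10 | methyl (2R)-2-hydroxy-2-methyl-4-oxo-6-(trimethylsilyl)hex-5-ynoate | COC(=O)[C@](C)(O)CC(=O)C#C[Si](C)(C)C | intermediate
11 | methyl (2R,4S)-2,4-dihydroxy-2-methyl-6-(trimethylsilyl)hex-5-ynoate (not isolated) | COC(=O)[C@](C)(O)C[C@H](O)C#C[Si](C)(C)C | intermediate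
12 | (3R,5S)-3-hydroxy-3-methyl-5-[(trimethylsilyl)ethynyl]oxolan-2-one | O=C1O[C@H](C#C[Si](C)(C)C)C[C@@]1(C)O | intermediate
13 | (3R,5S)-3-methyl-5-[(trimethylsilyl)ethynyl]oxolane-2,3-diol (C2 epimers) | OC1O[C@H](C#C[Si](C)(C)C)C[C@@]1(C)O | intermediate
14 | (3R,7R,9S)-6,7,9-trihydroxy-3,7-dimethyl-11-(trimethylsilyl)undec-1-en-10-yn-3-yl formate (C6 epimers) | C=C[C@](C)(OC=O)CCC(O)[C@](C)(O)C[C@H](O)C#C[Si](C)(C)C | intermediate
15 | chlorodi(propan-2-yl)silyl ether of 5 (not isolated) | C=C(COCc1ccc(OC)cc1)CO[Si](Cl)(C(C)C)C(C)C | intermediate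
16 | 14 with O8 bound to Si(i-Pr)2–O–CH2C(=CH2)CH2OPMB; C1–OH and C10–OH free | C=C[C@](C)(OC=O)CCC(O)[C@](C)(O)C[C@@H](C#C[Si](C)(C)C)O[Si](C(C)C)(C(C)C)OCC(=C)COCc1ccc(OC)cc1 | intermediate
17 | 16 with the C1/C10 diol closed as cyclic orthoacetate (2-methoxy-2-methyl-1,3-dioxolane) | C=C[C@](C)(OC=O)CCC1OC(C)(OC)O[C@]1(C)C[C@@H](C#C[Si](C)(C)C)O[Si](C(C)C)(C(C)C)OCC(=C)COCc2ccc(OC)cc2 | intermediate
18 | dienyne: 17 without formyl and C-silyl groups (4R tertiary alcohol, terminal alkyne) | C=C[C@](C)(O)CCC1OC(C)(OC)O[C@]1(C)C[C@@H](C#C)O[Si](C(C)C)(C(C)C)OCC(=C)COCc2ccc(OC)cc2 | intermediate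
19 | triene: seven-membered O8–Si(i-Pr)2–O13 ring with C7=C11, vinyl (C6) on C7, CH2OPMB on C11; C5 vinyl carbinol intact (not isolated) | C=C[C@](C)(O)CCC1OC(C)(OC)O[C@]1(C)C[C@@H]2O[Si](C(C)C)(C(C)C)OCC(COCc3ccc(OC)cc3)=C2C=C | intermediate
20 | ring A diene (4R,5Z,8S,10R): C4–OH, 5Z olefin, O8/O13 silaketal, O12–PMB, C1/C10 orthoacetate | CC(C)[Si]3(C(C)C)O[C@H]1C[C@@]4(C)OC(C)(OC)OC4CC[C@@](C)(O)/C=C\C1=C(COCc5ccc(OC)cc5)CO3 | intermediate
21 | cis-5,6-epoxide of 20 (4R,5S,6S,8S,10R) | CC(C)[Si]3(C(C)C)O[C@H]1C[C@@]4(C)OC(C)(OC)OC4CC[C@@](C)(O)[C@H]2O[C@H]2C1=C(COCc5ccc(OC)cc5)CO3 | intermediate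
22 | 21 without the silicon bridge: C4–OH, C8–OH, C13–OH, cis-5,6-epoxide; C12 cis to C6 (not isolated) | O[C@H]1C[C@@]3(C)OC(C)(OC)OC3CC[C@@](C)(O)[C@H]2O[C@H]2/C1=C(\COCc4ccc(OC)cc4)CO | intermediate
23 | Payne product (4R,5R,6S,8S,10R): 4,5-epoxide, C6–OH, C8–OH, C13–OH, O12–PMB | O[C@H]1C[C@@]3(C)OC(C)(OC)OC3CC[C@@]2(C)O[C@@H]2[C@@H](O)/C1=C(\COCc4ccc(OC)cc4)CO | intermediate
24 | C13 acetate of 23 | O[C@H]1C[C@@]3(C)OC(C)(OC)OC3CC[C@@]2(C)O[C@@H]2[C@@H](O)/C1=C(\COCc4ccc(OC)cc4)COC(C)=O | intermediate
25 | 24 with free C12–OH | O[C@H]1C[C@@]3(C)OC(C)(OC)OC3CC[C@@]2(C)O[C@@H]2[C@@H](O)/C1=C(\CO)COC(C)=O | intermediate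
26 | butenolide with C8–OH, C13–OAc, C1/C10 orthoacetate | O[C@H]1C[C@@]3(C)OC(C)(OC)OC3CC[C@@]2(C)O[C@@H]2[C@H]2OC(=O)C(COC(C)=O)=C12 | intermediate
27 | C8 methacrylate of 26 | C=C(C)C(=O)O[C@H]1C[C@@]3(C)OC(C)(OC)OC3CC[C@@]2(C)O[C@@H]2[C@H]2OC(=O)C(COC(C)=O)=C12 | intermediate
28 | 1-hydroxy-1-deoxo-glaucolide A (C10–OAc, C1–OH; not isolated) | C=C(C)C(=O)O[C@H]1C[C@@](C)(OC(C)=O)C(O)CC[C@@]2(C)O[C@@H]2[C@H]2OC(=O)C(COC(C)=O)=C12 | intermediate
29 | glaucolide A (4R,5R,6S,8S,10R) | C=C(C)C(=O)O[C@H]1C[C@@](C)(OC(C)=O)C(=O)CC[C@@]2(C)O[C@@H]2[C@H]2OC(=O)C(COC(C)=O)=C12 | target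

**Step count and risks**

Total step count: 19. Longest linear sequence: 16 steps (steps 4 to 19, from 6).

Steps most likely to fail:

1. Step 12. The ruthenium alkylidene may load first on the C5 vinyl group and add to the alkyne in the wrong sense, or the diene stage may oligomerise or give the E olefin. Fallback, setting out from 18: run only the enyne stage (ethylene, 40 °C) and isolate triene 19, then close ring A by carbonyl chemistry. Lemieux–Johnson cleavage (OsO4 cat., NMO; then NaIO4) of both vinyl groups gives the dialdehyde F1. SmI2 pinacol cyclisation at high dilution gives the cis-5,6-diol F2. 1,1'-Thiocarbonyldiimidazole gives the cyclic thionocarbonate F3. Corey–Winter elimination with 1,3-dimethyl-2-phenyl-1,3,2-diazaphospholidine (syn elimination of the cis-diol gives the Z olefin) returns to the route at 20.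

2. Step 14. The Payne equilibrium may not lie far enough on the side of the 4,5-epoxide inside the ten-membered ring, or hydroxide may open the vinyl epoxide. Fallback, setting out from 21 with the silicon bridge still in place: NaH in THF at 0 °C followed by Et3SiCl traps the rearranged secondary alkoxide kinetically as the C6 triethylsilyl ether F4 (Payne rearrangement with silyl trapping). n-Bu4NF then removes both silicon groups and returns to the route at 23.

3. Step 13. Facial selectivity may be poor if the ring prefers the conformer with the methyl group inside, or the diene may be over-oxidised. Fallback, setting out from 20 and returning at 21 with no new intermediate: replace substrate-directed control by reagent control, using Hf(Ot-Bu)4 with a chiral bis-hydroxamic acid ligand and cumene hydroperoxide, a catalyst system made for tertiary allylic alcohols, with the ligand enantiomer chosen to give the 5S,6S epoxide.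

Further compounds
F1 | step 12 | dialdehyde from 19 (C5 and C6 formyl groups in place of the two vinyl groups) | O=C[C@](C)(O)CCC1OC(C)(OC)O[C@]1(C)C[C@@H]2O[Si](C(C)C)(C(C)C)OCC(COCc3ccc(OC)cc3)=C2C=O
F2 | step 12 | cis-5,6-diol of ring A (pinacol product; C5/C6 cis, either face) | CC(C)[Si]3(C(C)C)O[C@H]1C[C@@]4(C)OC(C)(OC)OC4CC[C@@](C)(O)C(O)C(O)C1=C(COCc5ccc(OC)cc5)CO3
F3 | step 12 | 5,6-cyclic thionocarbonate of F2 | CC(C)[Si]3(C(C)C)O[C@H]1C[C@@]4(C)OC(C)(OC)OC4CC[C@@](C)(O)C2OC(=S)OC2C1=C(COCc5ccc(OC)cc5)CO3
F4 | step 14 | C6 triethylsilyl ether of the 4,5-epoxide with the O8/O13 silicon bridge intact | CC(C)[Si]3(C(C)C)O[C@H]1C[C@@]4(C)OC(C)(OC)OC4CC[C@@]2(C)O[C@@H]2[C@@H](O[Si](CC)(CC)CC)C1=C(COCc5ccc(OC)cc5)CO3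
F0 | step 13 | none | none
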